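(The readings stem from a simulated flask for an exercise.)

Late in the north run, from 2.00 min to 4.00 min, E gained 2.1 percentage points and X gained 1.6 points, a ratio of 1.31, and I wanted to know what such a ratio is worth in a fed flask.

| flask | Z | L | temperature | remark | time |
|---|---|---|---|---|---|
| north | 0.24 M | 1 equiv | 20 °C | run made earlier |  |
| west | 0.24 M | 1.4 equiv | 31 °C | run made earlier |  |
| south-east | 0.24 M | 2.2 equiv | 20 °C | run made earlier |  |
| dusk | 0.24 M | 1.00 equiv | 25 °C | everything together at the start | 6.0 min |
| autumn | 0.24 M | 1.00 equiv (fed, over 5.0 min) |  | the addition at 5 °C, then warmed to 25 °C; the feed brings no volume worth counting | 6.0 min |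
| noon | 0.24 M (fed, over 5.0 min) | 1.00 equiv | 25 °C | all else is in the flask from the start; the feed brings no volume worth counting | 6.0 min |
| summer | 0.24 M | 1.00 equiv (fed, over 5.0 min) | 25 °C | all else is in the flask from the start; the feed brings no volume worth counting | 6.0 min |

| run | time / min | E / % | X / % |
|---|---|---|---|
| north | 0.250 | 0.7 | 1.1 |
| north | 0.500 | 0.9 | 1.9 |
| north | 1.00 | 2.8 | 3.6 |
| north | 2.00 | 3.8 | 5.2 |
| north | 4.00 | 5.9 | 6.8 |
| west | 1.00 | 2.2 | 13.1 |
| west | 2.00 | 2.9 | 20.5 |
| west | 3.00 | 2.9 | 26.3 |
| west | 4.00 | 2.8 | 29.4 |
| west | 5.00 | 2.7 | 32.3 |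
| south-east | 0.417 | 0.5 | 6.7 |
| south-east | 0.667 | 0.3 | 11.4 |
| south-east | 1.33 | 0.7 | 20.2 |
| south-east | 2.50 | 1.0 | 32.8 |
| south-east | 5.00 | 0.8 | 51.3 |

(scatter of a reading: 0.5 percentage points)

- percent here means Z units held: one E counts as two
- steps thought possible: Z + L -> G; L + G -> X; Z + G -> E

1. the flask with the highest amount of E, in percent of the Z charged ("all alike" if they lie within 1.5 percentage points) (dusk / autumn / noon / summer / all alike)
2. final E, as a percentage of the Z charged, in dusk
3. final E, as a percentage of the Z charged, in autumn
4. final E, as a percentage of the Z charged, in noon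
5. final E, as a percentage of the Z charged, in summer

E grows from G meeting Z, and X from G meeting L, so at one temperature the gain of E per gain of X is a fixed number times [Z]/[L]. The first 3 north rows sum to 4.4 points of E against 6.6 points of X, so I took 0.667 as the split s, the points of E gained per point of X where [Z] equals [L], a selectivity factor.

The late ratio, taken from differences of scattered readings, is higher, so by then north's Z/L read about 1.97. I put that back in. X spends a second L and E a second Z, so with equal charges Z minus L equals X minus E/2, which in north at 3.00 min, taken midway between the two late rows, reads 3.6 points. That puts north's L near 3.69 % and its Z near 7.27 %. For equal charges, with the side steps set aside, their geometric mean is about 1/(k·[Z]₀·t), which gives a rough reading of the first step in north, k = 26.8 /M/min.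

I carried k and s unchanged to 25 °C, as a rough step. At mid-feed, with the other partner taken at half its charge, I reckoned the fed species, L in summer and Z in noon, to stand where feed equals use, near 6.21 % of its charge, so the ratio of the two came to about 8.05. My s·Z/L at that moment came to 5.37 in summer and 0.0829 in noon.

The forecast gave summer as highest, with dusk 8 %, autumn 5 %, noon 6.5 % and summer 12.7 %: “Z stays in excess while G builds”.

The flasks gave summer as highest, with dusk 8.32 %, autumn 5.37 %, noon 5.03 % and summer 13.9 %.

Z + L → G (k = 0.327 /M/s, Ea = 43.0 kJ/mol); L + G → X (k = 0.0169 /M/s, Ea = 55.0 kJ/mol); Z + G → E (k = 0.00577 /M/s, Ea = 51.0 kJ/mol); (constants at 25 °C) Summer's E moved by 5 points at a Z charge of 0.139 M or 0.363 M, equivalents and time held. From 3.00 min to 5.00 min, summer's mean Z and L, with s as read in north, give s·Z/L = 1.65, and summer gained 1.63 of E per X. From 3.00 min to 6.00 min, dusk's give 1.87, and it gained 2.19.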